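**Retrosynthetic overview**
1. Sauriol A is a twofold-symmetric 8,8'-linked dibenzylbutane. Its only stereocenters, C8 and C8', each carry a methyl group and sit next to a benzylic CH2 (C7, C7') on rings A and B. With C7 and C7' as aryl ketones both centers become enolizable, and the C7/C7' oxygens can later be removed as benzylic C–O bonds.
2. Last disconnection: one hydrogenolysis cuts the two C7/C7' carbinol C–O bonds and the four O-benzyl ethers of a tetrabenzyl 1,4-diol.
3. Key disconnection: the diol comes from the racemic/meso 1,4-diketone by a double dynamic kinetic asymmetric hydrogenation, which forms C7–H and C7'–H and funnels C8 and C8' to one configuration.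
4. The diketone comes from oxidative enolate dimerization (C8–C8' bond) of two molecules of a propiophenone, made from 5-hydroxyvanillin by double benzylation, ethyl Grignard addition and oxidation.
5. No ring is formed at any stage; rings A and B are carried through from the aldehyde.

Key step: step 5

Assumption: RuCl2[(R)-xylbinap][(R)-daipen] is assigned from the usual sense for aryl ketones (S carbinol) combined with Felkin-type α-selection; only C8 and C8' matter in the end, so if the α-preference proved opposite the antipodal catalyst would be used.

Step 1
Reactants: 1 3,4-dihydroxy-5-methoxybenzaldehyde (5-hydroxyvanillin); 2 benzyl bromide (2.4 equiv in all)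
Product: 3 3,4-bis(benzyloxy)-5-methoxybenzaldehyde
Conditions: BnBr (2.4 equiv), K2CO3 (3 equiv), DMF, 60 °C
Reagents that add atoms: benzyl bromide (the second equivalent of 2), BrCc1ccccc1
Why: Twofold Williamson ether synthesis, in which carbonate deprotonates both phenols and each phenoxide displaces bromide from one molecule of 2 by SN2; the aldehyde has no α-hydrogen and is inert to K2CO3.

Step 2
Reactants: 3 3,4-bis(benzyloxy)-5-methoxybenzaldehyde; 4 ethylmagnesium bromide
Product: 5 1-[3,4-bis(benzyloxy)-5-methoxyphenyl]propan-1-ol (racemic)
Conditions: EtMgBr, THF, 0 °C; then aq NH4Cl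
Reagents that add atoms: none
Why: Grignard 1,2-addition to a non-enolizable aryl aldehyde; the new carbinol center is racemic and is removed by the oxidation in step 3.

Step 3
Reactants: 5 1-[3,4-bis(benzyloxy)-5-methoxyphenyl]propan-1-ol
Product: 6 1-[3,4-bis(benzyloxy)-5-methoxyphenyl]propan-1-one
Conditions: Dess–Martin periodinane, CH2Cl2, 0 °C to rt
Reagents that add atoms: none
Why: Dess–Martin oxidation of a secondary benzylic alcohol by ligand exchange at iodine and loss of the carbinol hydrogen; the benzyl and methyl aryl ethers are inert.

Step 4
Reactants: 6 1-[3,4-bis(benzyloxy)-5-methoxyphenyl]propan-1-one (two molecules, both converted into the enolate)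
Product: 8 1,4-bis[3,4-bis(benzyloxy)-5-methoxyphenyl]-2,3-dimethylbutane-1,4-dione (racemic plus meso isomers), via lithium enolate 7 (not isolated)
Conditions: LiN(i-Pr)2 (LDA, 1.05 equiv), THF, −78 °C; then CuCl2 (1.1 equiv), DMF, −78 °C to rt
Reagents that add atoms: second molecule of ketone 6, 1-[3,4-bis(benzyloxy)-5-methoxyphenyl]propan-1-one, CCC(=O)c1cc(OC)c(OCc2ccccc2)c(OCc2ccccc2)c1
Why: Oxidative enolate homocoupling, in which divalent copper oxidizes the lithium enolate by one electron and two of the resulting α-keto radicals (or copper enolates) join at carbon to form the C8–C8' bond between two molecules of 6; no stereocontrol is sought because both centers are re-equilibrated in step 5.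

Step 5
Reactants: 8 1,4-bis[3,4-bis(benzyloxy)-5-methoxyphenyl]-2,3-dimethylbutane-1,4-dione (racemic plus meso isomers)
Product: 10 (1S,2S,3S,4S)-1,4-bis[3,4-bis(benzyloxy)-5-methoxyphenyl]-2,3-dimethylbutane-1,4-diol, via hydroxy ketone 9 (not isolated)
Conditions: H2 (8 atm), RuCl2[(R)-xylbinap][(R)-daipen] (2 mol %), KOt-Bu (20 mol %), i-PrOH–toluene, 30 °C
Reagents that add atoms: none
Why: Proposed new method: the divalent ruthenium hydride formed from the dichloride, KOt-Bu and H2 delivers Ru–H and N–H to each aryl ketone through an outer-sphere six-membered transition state, while the alkoxide keeps C2 and C3 (C8 and C8' of the lignan) epimerizing through the aryl ketone enolates, so racemic and meso 8 interconvert and drain through the α-epimer that fits the catalyst. The closest known reaction type is the base-promoted dynamic kinetic hydrogenation of a racemic α-substituted aryl ketone with RuCl2(diphosphine)(diamine) catalysts, which has not been shown twice in sequence on an acyclic 1,4-diketone. No ring is closed and no skeletal bond is formed, only the C1–H and C4–H bonds, and the carbonyl-selective catalyst should leave the benzyl ethers and arenes untouched. The carbinol centers C1 and C4 are set by the catalyst's choice of carbonyl face (aryl against sec-alkyl), and C2 and C3 by its preference for the α-epimer that turns the α-hydrogen toward the incoming hydride in a Felkin-type arrangement; C2 is frozen once C1 is reduced (9), since it is then no longer α to a carbonyl, and C3 keeps epimerizing until C4 is reduced in the same sense. The step needs enolization faster than reduction and strong discrimination between α-epimers: the first rests on the acidity of the α-hydrogens of the two aryl ketones under alkoxide at modest H2 pressure, the second on the matched xylBINAP/DAIPEN pair, and because two catalyst-controlled events follow each other an error should end in a separable diastereomer and not in the enantiomer.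

Step 6
Reactants: 10 (1S,2S,3S,4S)-1,4-bis[3,4-bis(benzyloxy)-5-methoxyphenyl]-2,3-dimethylbutane-1,4-diol
Product: 11 sauriol A [5,5'-((2R,3R)-2,3-dimethylbutane-1,4-diyl)bis(3-methoxybenzene-1,2-diol)]
Conditions: H2 (3 atm), Pd(OH)2/C, EtOAc–AcOH (degassed), rt; filtration and work-up under argon
Reagents that add atoms: none
Why: Catalytic hydrogenolysis, in which the four benzyl ethers and the two benzylic C–OH bonds (each on an electron-rich ring with a para oxygen) are cleaved at the palladium surface with acetic acid as the only acid, so that the benzylic positions are not ionized; C8 and C8' are not touched and keep their geometry, which reads R,R once C7 and C7' have lost oxygen and the CIP priorities change.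

**Compound list**
1 | 3,4-dihydroxy-5-methoxybenzaldehyde (5-hydroxyvanillin) | COc1cc(C=O)cc(O)c1O | starting material
2 | benzyl bromide | BrCc1ccccc1 | starting material
3 | 3,4-bis(benzyloxy)-5-methoxybenzaldehyde | COc1cc(C=O)cc(OCc2ccccc2)c1OCc1ccccc1 | intermediate
4 | ethylmagnesium bromide | CC[Mg]Br | starting material
5 | 1-[3,4-bis(benzyloxy)-5-methoxyphenyl]propan-1-ol (racemic) | CCC(O)c1cc(OC)c(OCc2ccccc2)c(OCc2ccccc2)c1 | intermediate
6 | 1-[3,4-bis(benzyloxy)-5-methoxyphenyl]propan-1-one | CCC(=O)c1cc(OC)c(OCc2ccccc2)c(OCc2ccccc2)c1 | intermediate
7 | lithium (Z)-1-[3,4-bis(benzyloxy)-5-methoxyphenyl]prop-1-en-1-olate (Z geometry expected, not isolated) | [Li+].C/C=C(\[O-])c1cc(OC)c(OCc2ccccc2)c(OCc2ccccc2)c1 | intermediate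
8 | 1,4-bis[3,4-bis(benzyloxy)-5-methoxyphenyl]-2,3-dimethylbutane-1,4-dione (racemic plus meso isomers) | COc1cc(C(=O)C(C)C(C)C(=O)c2cc(OC)c(OCc3ccccc3)c(OCc3ccccc3)c2)cc(OCc2ccccc2)c1OCc1ccccc1 | intermediate
9 | (3S,4S)-1,4-bis[3,4-bis(benzyloxy)-5-methoxyphenyl]-4-hydroxy-2,3-dimethylbutan-1-one (C2 epimers in equilibrium, not isolated) | COc1cc([C@@H](O)[C@@H](C)C(C)C(=O)c2cc(OC)c(OCc3ccccc3)c(OCc3ccccc3)c2)cc(OCc2ccccc2)c1OCc1ccccc1 | intermediate
10 | (1S,2S,3S,4S)-1,4-bis[3,4-bis(benzyloxy)-5-methoxyphenyl]-2,3-dimethylbutane-1,4-diol | COc1cc([C@@H](O)[C@@H](C)[C@H](C)[C@H](O)c2cc(OC)c(OCc3ccccc3)c(OCc3ccccc3)c2)cc(OCc2ccccc2)c1OCc1ccccc1 | intermediate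
11 | sauriol A, 5,5'-[(2R,3R)-2,3-dimethylbutane-1,4-diyl]bis(3-methoxybenzene-1,2-diol) | COc1cc(C[C@@H](C)[C@H](C)Cc2cc(O)c(O)c(OC)c2)cc(O)c1O | target

**Totals**
Total step count: 6. Longest linear sequence: 6 steps (1 to 11).

**Steps most likely to fail**

1. Step 5 (bears "Proposed new method:"). Three things may go wrong:
   - epimerization at C8/C8' may be too slow relative to hydrogenation, so material is reduced in the mismatched α-configuration;
   - the catalyst may discriminate too weakly between α-epimers;
   - the mono-reduced material may rest as a lactol and slow the second reduction.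

   Fallback with known chemistry, setting out from 8 and coming back to the route at 10: the racemic diastereomer of the diketone F1 is separated from the meso isomer by crystallization or chromatography, and the meso isomer is returned by equilibration with DBU. F1 is then reduced by Corey–Bakshi–Shibata reduction (BH3·SMe2, 2-methyl-CBS-oxazaborolidine of the handedness required for 10, THF, −20 °C), Lewis acidic conditions under which C8 should not epimerize. Reagent control should make both carbinols S, so the (2S,3S) half of the racemate gives 10 and the (2R,3R) half gives the diastereomeric (1S,2R,3R,4S)-diol F2. The two are separated on silica, and 10 rejoins the route at step 6. Contamination of 10 by its enantiomer would require two successive reagent-control errors.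

2. Step 6. Three things may go wrong:
   - the electron-rich benzylic carbons may ionize, followed by Friedel–Crafts closure onto the other ring or loss of the C8 proton, which would erase the stereocenters;
   - C–O cleavage may stall at a mono-ol or 2,5-diaryltetrahydrofuran stage;
   - the free catechols may oxidize in air during work-up.

   Fallback, setting out from 10 and coming back to the route at 11: acetylation (Ac2O, pyridine, DMAP, CH2Cl2, rt) gives the (1S,2S,3S,4S)-diacetate F3. Its activated benzylic esters and the benzyl ethers are cleaved by H2 over Pd/C in EtOAc–EtOH at rt with no added acid, which should give 11 directly.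

3. Step 4. Three things may go wrong:
   - CuCl2 may chlorinate the enolate at the α-carbon;
   - coupling may be incomplete, with return of ketone;
   - the product may be oxidized further.

   Fallback, setting out from 6 and coming back to the route at 8: α-bromination (CuBr2, EtOAc–CHCl3, reflux) gives the racemic 2-bromo ketone F4. Enolate 7, made from a second portion of 6 with LiN(i-Pr)2 in THF at −78 °C, is alkylated with F4 (THF–DMPU, −78 °C to rt; SN2 of an enolate on an α-bromo ketone). This should give 8 as an isomer mixture, which is all that step 5 requires.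

**Further compounds**
F1 | step 5 | racemic 1,4-bis[3,4-bis(benzyloxy)-5-methoxyphenyl]-2,3-dimethylbutane-1,4-dione, (2S,3S)/(2R,3R) pair, the 2S,3S enantiomer drawn | COc1cc(C(=O)[C@@H](C)[C@H](C)C(=O)c2cc(OC)c(OCc3ccccc3)c(OCc3ccccc3)c2)cc(OCc2ccccc2)c1OCc1ccccc1
F2 | step 5 | (1S,2R,3R,4S)-1,4-bis[3,4-bis(benzyloxy)-5-methoxyphenyl]-2,3-dimethylbutane-1,4-diol | COc1cc([C@@H](O)[C@H](C)[C@@H](C)[C@H](O)c2cc(OC)c(OCc3ccccc3)c(OCc3ccccc3)c2)cc(OCc2ccccc2)c1OCc1ccccc1
F3 | step 6 | (1S,2S,3S,4S)-1,4-bis[3,4-bis(benzyloxy)-5-methoxyphenyl]-2,3-dimethylbutane-1,4-diyl diacetate | COc1cc([C@@H](OC(C)=O)[C@@H](C)[C@H](C)[C@H](OC(C)=O)c2cc(OC)c(OCc3ccccc3)c(OCc3ccccc3)c2)cc(OCc2ccccc2)c1OCc1ccccc1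
F4 | step 4 | 1-[3,4-bis(benzyloxy)-5-methoxyphenyl]-2-bromopropan-1-one (racemic) | CC(Br)C(=O)c1cc(OC)c(OCc2ccccc2)c(OCc2ccccc2)c1
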